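**Retrosynthetic overview**

- Feature: in the cyclohexane ring, C5 (CHOBz) and C6 (CHOH) are adjacent carbinols, a pinacol retron. C6 sits next to the quaternary C1 (C(OH)(C7H2OBz)), so C5 is the only carbinol that can be inverted by SN2.
- Late stage: the C7 benzoate comes from selective primary acylation, the C2 hydroxyl from hydrogenolysis of a benzyl ether, and the C5 benzoate from Mitsunobu inversion of a cis-5,6-diol.
- Ring formation: the cyclohexane, the only ring of the target, is closed at the C5–C6 bond by SmI2 pinacol coupling of a 1,6-dialdehyde. C1–O and C7–O are held in a spiro-dioxolane, which is formed before the ring closure and removed after it.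
- Dialdehyde: C2 is set by an enantioselective Morita–Baylis–Hillman reaction of 4-oxobutyl pivalate (from butane-1,4-diol) with an activated acrylate. C1 is set by anti-dihydroxylation of the benzylated adduct.

Key step: step 10

Remark: atom numbers follow the target ring (C1 = C(OH)(C7H2OBz), C2 = CHOH, C3/C4 = CH2, C5 = CHOBz, C6 = CHOH). The acrylate is used as its hexafluoroisopropyl ester because the β-isocupreidine-catalysed Morita–Baylis–Hillman reaction is dependably enantioselective only with that ester; β-isocupreidine is assumed to be purchasable.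

**Route**

Step 1
Reactants: 1 butane-1,4-diol
Product: 2 4-hydroxybutyl 2,2-dimethylpropanoate
Conditions: PivCl (0.3 equiv), pyridine, CH2Cl2, 0 °C to rt
Reagents that add atoms: pivaloyl chloride, CC(C)(C)C(=O)Cl
Why: Statistical mono-acylation of a symmetrical diol used in excess (the surplus diol is removed by aqueous washing); the pivalate should survive every step up to the hydride reduction that removes it.

Step 2
Reactants: 2 4-hydroxybutyl 2,2-dimethylpropanoate
Product: 3 4-oxobutyl 2,2-dimethylpropanoate
Conditions: TEMPO (cat.), PhI(OAc)2, CH2Cl2, rt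
Reagents that add atoms: none
Why: Oxoammonium (TEMPO) oxidation of a primary alcohol stops at the aldehyde and does not touch the ester.

Step 3
Reactants: 3 4-oxobutyl 2,2-dimethylpropanoate; 4 1,1,1,3,3,3-hexafluoropropan-2-yl prop-2-enoate
Product: 5 1,1,1,3,3,3-hexafluoropropan-2-yl (3R)-6-[(2,2-dimethylpropanoyl)oxy]-3-hydroxy-2-methylidenehexanoate
Conditions: β-isocupreidine (10 mol%), DMF, −55 °C
Reagents that add atoms: none
Why: Asymmetric Morita–Baylis–Hillman reaction in which the quinuclidine nitrogen adds to the activated acrylate and the catalyst phenol hydrogen-bonds the aldolate, so that this catalyst/ester pair should deliver the (R)-carbinol that becomes C2.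

Step 4
Reactants: 5 hexafluoroisopropyl ester adduct
Product: 6 methyl (3R)-6-[(2,2-dimethylpropanoyl)oxy]-3-hydroxy-2-methylidenehexanoate
Conditions: MeOH, Et3N, rt
Reagents that add atoms: methanol, CO
Why: Transesterification of an activated fluoroalkyl ester under mild base gives the robust methyl ester without touching the pivalate or the carbinol stereocentre.

Step 5
Reactants: 6 methyl ester adduct
Product: 7 methyl (3R)-3-(benzyloxy)-6-[(2,2-dimethylpropanoyl)oxy]-2-methylidenehexanoate
Conditions: BnOC(=NH)CCl3, TfOH (cat.), CH2Cl2/cyclohexane, 0 °C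
Reagents that add atoms: benzyl 2,2,2-trichloroacetimidate, N=C(OCc1ccccc1)C(Cl)(Cl)Cl
Why: Acid-catalysed trichloroacetimidate benzylation avoids the alkoxide, which would trigger oxa-Michael or retro-aldol pathways in this adduct, and leaves the C2–O bond and its configuration intact.

Step 6
Reactants: 7 benzyl ether
Product: 8 methyl (2S,3R)-3-(benzyloxy)-6-[(2,2-dimethylpropanoyl)oxy]-2-hydroxy-2-(hydroxymethyl)hexanoate
Conditions: OsO4 (cat.), NMO, acetone/H2O, rt
Reagents that add atoms: osmium tetroxide, O=[Os](=O)(=O)=O; N-methylmorpholine N-oxide, C[N+]1([O-])CCOCC1; water, O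
Why: Catalytic cis-dihydroxylation in which, with the allylic C–H eclipsing the alkene, OsO4 should add to the face opposite the allylic benzyloxy group (the empirical rule for osmylation of allylic ethers), setting the tertiary carbinol C1 as (2S).

Step 7
Reactants: 8 diol ester
Product: 9 methyl (4S)-4-[(1R)-1-(benzyloxy)-4-[(2,2-dimethylpropanoyl)oxy]butyl]-2,2-dimethyl-1,3-dioxolane-4-carboxylate
Conditions: Me2C(OMe)2, PPTS (cat.), CH2Cl2, rt
Reagents that add atoms: 2,2-dimethoxypropane, COC(C)(C)OC
Why: Acid-catalysed transketalisation ties the C1 and C7 hydroxyls into the five-membered dioxolane, the only cyclic acetal this 1,2-diol can form.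

Step 8
Reactants: 9 acetonide ester
Product: 10 (4R)-4-(benzyloxy)-4-[(4S)-4-(hydroxymethyl)-2,2-dimethyl-1,3-dioxolan-4-yl]butan-1-ol
Conditions: LiAlH4, THF, 0 °C to rt; H2O, aq. NaOH
Reagents that add atoms: none
Why: Hydride reduction converts the methyl ester into the C6 carbinol and cleaves the pivalate at C5 in the same operation, while the benzyl ether and the acetonide are inert.

Step 9
Reactants: 10 diol
Product: 11 (4S)-4-[(1R)-1-(benzyloxy)-4-oxobutyl]-2,2-dimethyl-1,3-dioxolane-4-carbaldehyde
Conditions: (COCl)2, DMSO, CH2Cl2, −78 °C; Et3N, −78 to 0 °C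
Reagents that add atoms: none
Why: Double Swern oxidation gives the 1,6-dialdehyde under non-acidic conditions; the C6 aldehyde has no α-hydrogen and cannot epimerise, and the crude product would be taken into step 10 directly after work-up.

Step 10
Reactants: 11 dialdehyde
Product: 12 (5R,6S,7S,10R)-10-(benzyloxy)-2,2-dimethyl-1,3-dioxaspiro[4.5]decane-6,7-diol
Conditions: SmI2 (3 equiv), t-BuOH (3 equiv), THF (0.01 M), −78 °C to rt; aq. NH4Cl
Reagents that add atoms: none
Why: Two equivalents of divalent samarium each transfer one electron to an aldehyde, and the ketyls (or a ketyl and the second samarium-bound carbonyl) combine to form the C5–C6 bond; this is the known SmI2 pinacol cyclisation of 1,6-dialdehydes to cis-cyclohexane-1,2-diols. The cyclohexane closes in a 6-exo-trig mode, the C6 ketyl carbon attacking the C5 carbonyl carbon with that oxygen outside the ring. C5 is set cis to C6 because both oxygens remain bound to trivalent samarium in a bridged transition state. C6 is set by the quaternary C1: the C6–O–Sm bond should turn away from the C1–O bond of the dioxolane to minimise dipole and lone-pair repulsion, so the diol should form on the face opposite the acetal oxygen. The step needs cyclisation over intermolecular coupling and the cis diol anti to the C1 oxygen; high dilution, low temperature and the non-epimerisable spiro-acetonide at C1 are meant to secure both. The C5 configuration formed here is deliberately the opposite of the target and is corrected in step 11.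

Step 11
Reactants: 12 cis-diol; 13 benzoic acid
Product: 14 (5R,6S,7R,10R)-10-(benzyloxy)-6-hydroxy-2,2-dimethyl-1,3-dioxaspiro[4.5]decan-7-yl benzoate
Conditions: PPh3, DIAD, toluene, 0 °C to rt
Reagents that add atoms: none
Why: Mitsunobu esterification in which only the C5 hydroxyl can be displaced (C6 is neopentyl-like next to the quaternary C1, and a cis-diol cannot close to an epoxide), so benzoate should attack the C5 oxyphosphonium ion by SN2 with inversion.

Step 12
Reactants: 14 monobenzoate
Product: 15 (1R,2S,3R,4R)-4-(benzyloxy)-2,3-dihydroxy-3-(hydroxymethyl)cyclohexyl benzoate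
Conditions: AcOH/H2O (4:1), 40 °C
Reagents that add atoms: none
Why: Mild aqueous acid hydrolyses the dioxolane without cleaving the benzoate or the benzyl ether, and acid keeps acyl migration from C5–O to C6–O slow.

Step 13
Reactants: 15 triol
Product: 16 [(1R,2R,5R,6S)-5-(benzoyloxy)-2-(benzyloxy)-1,6-dihydroxycyclohexyl]methyl benzoate
Conditions: BzCl (1.05 equiv), pyridine, CH2Cl2, −30 to 0 °C
Reagents that add atoms: benzoyl chloride, O=C(Cl)c1ccccc1
Why: Low-temperature acylation should select the primary C7 hydroxyl over the tertiary C1 hydroxyl and the hindered secondary C6 hydroxyl, both of which flank the quaternary centre.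

Step 14
Reactants: 16 benzyl ether dibenzoate
Product: 17 [(1S,2R,5R,6S)-5-(benzoyloxy)-1,2,6-trihydroxycyclohexyl]methyl benzoate (target)
Conditions: H2 (1 atm), Pd/C, EtOAc, rt
Reagents that add atoms: none
Why: Catalytic hydrogenolysis cleaves the benzylic C–O bond of the C2 ether, while the two benzoate esters, which have no benzylic C–O bond, are stable under neutral conditions.

**Compound list**

1 | butane-1,4-diol | OCCCCO | starting material
2 | 4-hydroxybutyl 2,2-dimethylpropanoate | CC(C)(C)C(=O)OCCCCO | intermediate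
3 | 4-oxobutyl 2,2-dimethylpropanoate | CC(C)(C)C(=O)OCCCC=O | intermediate
4 | 1,1,1,3,3,3-hexafluoropropan-2-yl prop-2-enoate | C=CC(=O)OC(C(F)(F)F)C(F)(F)F | starting material
5 | 1,1,1,3,3,3-hexafluoropropan-2-yl (3R)-6-[(2,2-dimethylpropanoyl)oxy]-3-hydroxy-2-methylidenehexanoate | C=C(C(=O)OC(C(F)(F)F)C(F)(F)F)[C@H](O)CCCOC(=O)C(C)(C)C | intermediate
6 | methyl (3R)-6-[(2,2-dimethylpropanoyl)oxy]-3-hydroxy-2-methylidenehexanoate | C=C(C(=O)OC)[C@H](O)CCCOC(=O)C(C)(C)C | intermediate
7 | methyl (3R)-3-(benzyloxy)-6-[(2,2-dimethylpropanoyl)oxy]-2-methylidenehexanoate | C=C(C(=O)OC)[C@H](OCc1ccccc1)CCCOC(=O)C(C)(C)C | intermediate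
8 | methyl (2S,3R)-3-(benzyloxy)-6-[(2,2-dimethylpropanoyl)oxy]-2-hydroxy-2-(hydroxymethyl)hexanoate | COC(=O)[C@](O)(CO)[C@H](OCc1ccccc1)CCCOC(=O)C(C)(C)C | intermediate
9 | methyl (4S)-4-[(1R)-1-(benzyloxy)-4-[(2,2-dimethylpropanoyl)oxy]butyl]-2,2-dimethyl-1,3-dioxolane-4-carboxylate | COC(=O)[C@]1(COC(C)(C)O1)[C@H](OCc1ccccc1)CCCOC(=O)C(C)(C)C | intermediate
10 | (4R)-4-(benzyloxy)-4-[(4S)-4-(hydroxymethyl)-2,2-dimethyl-1,3-dioxolan-4-yl]butan-1-ol | OC[C@]1(COC(C)(C)O1)[C@H](OCc1ccccc1)CCCO | intermediate
11 | (4S)-4-[(1R)-1-(benzyloxy)-4-oxobutyl]-2,2-dimethyl-1,3-dioxolane-4-carbaldehyde | O=C[C@]1(COC(C)(C)O1)[C@H](OCc1ccccc1)CCC=O | intermediate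
12 | (5R,6S,7S,10R)-10-(benzyloxy)-2,2-dimethyl-1,3-dioxaspiro[4.5]decane-6,7-diol | O[C@H]1[C@@H](O)CC[C@@H](OCc2ccccc2)[C@@]12COC(C)(C)O2 | intermediate
13 | benzoic acid | O=C(O)c1ccccc1 | starting material
14 | (5R,6S,7R,10R)-10-(benzyloxy)-6-hydroxy-2,2-dimethyl-1,3-dioxaspiro[4.5]decan-7-yl benzoate | O[C@H]1[C@H](OC(=O)c2ccccc2)CC[C@@H](OCc2ccccc2)[C@@]12COC(C)(C)O2 | intermediate
15 | (1R,2S,3R,4R)-4-(benzyloxy)-2,3-dihydroxy-3-(hydroxymethyl)cyclohexyl benzoate | OC[C@]1(O)[C@H](OCc2ccccc2)CC[C@@H](OC(=O)c2ccccc2)[C@@H]1O | intermediate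
16 | [(1R,2R,5R,6S)-5-(benzoyloxy)-2-(benzyloxy)-1,6-dihydroxycyclohexyl]methyl benzoate | O=C(OC[C@]1(O)[C@H](OCc2ccccc2)CC[C@@H](OC(=O)c2ccccc2)[C@@H]1O)c1ccccc1 | intermediate
17 | [(1S,2R,5R,6S)-5-(benzoyloxy)-1,2,6-trihydroxycyclohexyl]methyl benzoate | O=C(OC[C@]1(O)[C@H](O)CC[C@@H](OC(=O)c2ccccc2)[C@@H]1O)c1ccccc1 | target

**Totals**

Total step count: 14. Longest linear sequence: 14 steps (from 1 to 17).

**Steps most likely to fail, with fallbacks**

1. Step 10 (key step). What may go wrong:
   - the ketyl coupling may discriminate poorly between the two faces at the spiro centre, so that the diol forms on the side of the dioxolane oxygen;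
   - the dialdehyde may be reduced or coupled intermolecularly instead of cyclising.

   Fallback: setting out from dialdehyde 11, both formyl groups would be methylenated with Ph3P=CH2 (from Ph3PCH3Br and KN(SiMe3)2, THF) to give (4S)-4-[(1R)-1-(benzyloxy)pent-4-en-1-yl]-4-ethenyl-2,2-dimethyl-1,3-dioxolane F1. Ring-closing metathesis with the second-generation Grubbs catalyst (CH2Cl2, 40 °C) would join C5 and C6 as an alkene and give (5S,10R)-10-(benzyloxy)-2,2-dimethyl-1,3-dioxaspiro[4.5]dec-6-ene F2. Cis-dihydroxylation with OsO4 (cat.)/NMO, which in cyclohexenes adds anti to an allylic C–O bond, should then give diol 12, where the route is rejoined.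

2. Step 6. What may go wrong: acyclic allylic control of the osmylation may be weak, so that both faces of the 1,1-disubstituted alkene react and C1 is formed as a mixture.

   Fallback: setting out from adduct 6, the stereocontrol would be made cyclic.
   - Reduction with i-Bu2AlH (CH2Cl2, −78 to 0 °C) would cleave both esters to (3R)-2-methylidenehexane-1,3,6-triol F3.
   - PhCH(OMe)2 with catalytic camphorsulfonic acid would tie the 1,3-diol into 3-[(2S,4R)-5-methylidene-2-phenyl-1,3-dioxan-4-yl]propan-1-ol F4, with both ring substituents equatorial.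
   - OsO4 (cat.)/NMO should attack the exocyclic alkene from the axial direction, which is unhindered in a 1,3-dioxane and leads to the new tertiary hydroxyl cis to the equatorial side chain. This gives (2S,4R,5R)-5-(hydroxymethyl)-4-(3-hydroxypropyl)-2-phenyl-1,3-dioxan-5-ol F5.
   - Me2C(OMe)2/PPTS would give 3-[(5S,6R,8S)-2,2-dimethyl-8-phenyl-1,3,7,9-tetraoxaspiro[4.5]decan-6-yl]propan-1-ol F6.
   - Reductive opening of the benzylidene acetal with i-Bu2AlH (CH2Cl2, 0 °C) should cleave at the less hindered primary oxygen, leaving the benzyl group on the C2 oxygen and freeing the C6 hydroxyl. This is diol 10, where the route is rejoined, so steps 5 to 8 are bypassed.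

3. Step 11. What may go wrong: the cis-diol may be held as an unreactive dioxaphosphorane, or the activated C5 alcohol may eliminate instead of being displaced.

   Fallback: setting out from diol 12, SOCl2/Et3N (CH2Cl2, 0 °C) would give the 6,7-cyclic sulfite of 12 (epimers at sulfur) F7, and RuCl3 (cat.)/NaIO4 (MeCN/H2O) would oxidise it to the 6,7-cyclic sulfate of 12 F8. Tetrabutylammonium benzoate (DMF, rt) should open the sulfate by SN2 at C5, the only carbon open to backside attack, giving (5S,6S,7R,10R)-10-(benzyloxy)-2,2-dimethyl-6-(sulfooxy)-1,3-dioxaspiro[4.5]decan-7-yl benzoate F9. Hydrolysis of the sulfate monoester with H2SO4 (cat.) and a little H2O in THF would give 14, where the route is rejoined.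

Further compounds
F1 | step 10 | (4S)-4-[(1R)-1-(benzyloxy)pent-4-en-1-yl]-4-ethenyl-2,2-dimethyl-1,3-dioxolane | C=C[C@]1(COC(C)(C)O1)[C@H](OCc1ccccc1)CCC=C
F2 | step 10 | (5S,10R)-10-(benzyloxy)-2,2-dimethyl-1,3-dioxaspiro[4.5]dec-6-ene | C1=C[C@]2(COC(C)(C)O2)[C@H](OCc3ccccc3)CC1
F3 | step 6 | (3R)-2-methylidenehexane-1,3,6-triol | C=C(CO)[C@H](O)CCCO
F4 | step 6 | 3-[(2S,4R)-5-methylidene-2-phenyl-1,3-dioxan-4-yl]propan-1-ol | C=C1CO[C@H](c2ccccc2)O[C@@H]1CCCO
F5 | step 6 | (2S,4R,5R)-5-(hydroxymethyl)-4-(3-hydroxypropyl)-2-phenyl-1,3-dioxan-5-ol | OC[C@@]1(O)CO[C@H](c2ccccc2)O[C@@H]1CCCO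
F6 | step 6 | 3-[(5S,6R,8S)-2,2-dimethyl-8-phenyl-1,3,7,9-tetraoxaspiro[4.5]decan-6-yl]propan-1-ol | CC1(C)OC[C@@]2(O1)CO[C@H](c1ccccc1)O[C@@H]2CCCO
F7 | step 11 | 6,7-cyclic sulfite of 12 (epimers at sulfur) | O=S1O[C@H]2[C@@H](O1)CC[C@@H](OCc3ccccc3)[C@@]23COC(C)(C)O3
F8 | step 11 | 6,7-cyclic sulfate of 12 | O=S1(=O)O[C@H]2[C@@H](O1)CC[C@@H](OCc3ccccc3)[C@@]23COC(C)(C)O3
F9 | step 11 | (5S,6S,7R,10R)-10-(benzyloxy)-2,2-dimethyl-6-(sulfooxy)-1,3-dioxaspiro[4.5]decan-7-yl benzoate | OS(=O)(=O)O[C@H]1[C@H](OC(=O)c2ccccc2)CC[C@@H](OCc2ccccc2)[C@@]12COC(C)(C)O2
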